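## Structural features

The target 30 is a sesquiterpenoid ester on a trans-fused bicyclo[5.3.0]decane core, in which a seven-membered ring (C1–C7) and a five-membered ring (C5, C6, C8, C9, C10) share the C5–C6 bond. Core numbering used throughout: C1 is the ester-bearing CH, C2 a CH2, C3 the methyl carbinol, C4 a CH2, C5 and C6 the ring-fusion CH groups (C5 beside the epoxide CH), C7 the isopropyl-bearing CH, C8 the five-ring CH2, C9 the methyl-bearing epoxide carbon and C10 the epoxide CH; β is the face of H5 and α the face of H6. There are seven stereocentres (1R,3R,5S,6R,7S,9R,10S in this numbering): C9, C10, C5, C6, C7 and C1 form an unbroken chain (epoxide oxygen α, H5 β, H6 α, isopropyl α, acyloxy α), while C3 (OH α, CH3 β) stands alone, 1,3 to both C1 and C5. The fragile groups are the acid-sensitive trisubstituted epoxide, the tertiary alcohol (dehydration, and retro-aldol or elimination whenever a carbonyl sits at C5 or C1) and the aryl ester with its free, oxidisable phenol. The real difficulty is the seven-membered ring with four stereocentres, in particular the cis relation of the C1 oxygen and the C7 isopropyl group next to a trans ring fusion, and the face-selective epoxidation at the end. The key step exploits the fact that C5, C6, C7, C1, C2 and C3, with the C3 methyl and the C7 isopropyl group, are the ring of carvone (carbonyl carbon = C5, methyl-bearing carbon = C3, stereocentre = C7); the seven-membered ring is that six-membered ring with the single carbon C4 inserted between C5 and C3.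

## Logic of the disconnections

30 ⇒ 29. The C9–O and C10–O bonds are cut first, because the epoxide is the most acid-labile group and would survive none of the earlier reagents. What remains has a single alkene, so chemoselectivity is no issue. The forward step must deliver oxygen to the α face of the cyclopentene.

29 ⇒ 27 + 28. The C1–O(acyl) bond is cut with inversion at C1. The cis C1–O/C7-isopropyl relation is hard to set directly, whereas the trans alcohol is what an oxidation anti to isopropyl gives, and a β oxygen at C1 is useful earlier to steer C3. The aryl ester and the phenol are thereby kept out of every basic or reducing step. The forward step needs an SN2 displacement at a hindered secondary carbinol, with the tertiary hydroxyl and the phenol as spectators.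

27 ⇒ 26 ⇒ 24 + 25. The two O–Si bonds and the C9–CH3 bond are cut. Tracing the methyl group to 25 and an alkenyl triflate fixes the position of the C9=C10 alkene through enolate regiochemistry and not through an elimination. The coupling must not move the double bond.

24 ⇒ 22. The C5–H bond and the O–S bond are cut (reductive enolate trapping). The enone lets the ring-fusion hydrogen enter by protonation of a carbanion that can adopt the more stable trans fusion, and the same operation supplies the regiodefined enolate. The demand is trans fusion and trapping before the enolate equilibrates to the C8 side.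

22 ⇒ 20 ⇒ 19. The C5–C10 bond (seen as C5=C10 in 22) is cut by a retro-aldol condensation, which removes the five-membered ring and leaves a 1,4-diketone. The methyl ketone must be enolised in preference to the ring ketone, whose C4 enolate could expel the C3 silyloxy group; hence kinetic enolisation and a separate dehydration.

19 ⇒ 18 ⇒ 17 ⇒ 16 ⇒ 15. The C9=O bond is traced to a terminal alkene, the O–Si bond at C3 is cut, and the C3 carbinol is traced through the C4–O bond of an epoxy ketone to the enone double bond C3=C4. This turns the isolated C3 stereocentre into a facial-selectivity problem on a cycloheptenone that carries a β silyloxy group 1,3 to C3. The forward epoxidation must be α-selective and the β-hydroxy ketone must be capped at once.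

15 ⇒ 12 + 13. The C6–C8 bond is cut at the enone stage, because only there is C6 the single kinetically enolisable position; once the C3 carbinol exists, C4 and C6 would compete and a C4 enolate would eliminate. The alkylation must occur anti to the isopropyl group, which is also the thermodynamic outcome.

12 ⇒ 8 + 9. The C3–C4 and C4–C5 bonds are cut, which removes C4 and contracts the seven-membered enone to a six-membered silyl enol ether with the substitution pattern of carvone. The demand is an enol ether fixed on the methyl-bearing side and cleavage of the internal cyclopropane bond only.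

8 ⇒ 6 ⇒ 5 ⇒ 4 ⇒ 2 ⇒ 1. The C3–H and enol O–Si bonds (conjugate reduction with trapping), the O–Si bond at C1, the C1–O bond (γ-oxidation through a dienol ether) and the two C–H bonds of the isopropyl group are cut in turn. All ring carbons and the C7 stereocentre then come from 1. The oxidation must go to the γ- and not the α-carbon and anti to the isopropyl group, and the hydrogenation must spare the enone.

## Other disconnections considered

Alternative 1: The cut is C5–C6, C8–C9 and C9–C10 at once. In the forward sense the allene-yne A1 (terminal alkyne C10≡C5, 1,1-disubstituted allene C7=C6=C8 with the isopropyl group on C7, both carbinols silylated) would undergo an allenic Pauson–Khand cyclocarbonylation with [Rh(CO)2Cl]2 (monovalent rhodium) under CO, the distal allene double bond reacting, to give the bicyclic dienone A2.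
- In its favour: both rings and three C–C bonds arise in one step, the preference of rhodium for the distal double bond is what a seven-membered ring needs, and C1 and C3 already have their final configuration in A1, so no late inversion is required.
- Against it here: A2 is flat at C5, C6 and C7, so three contiguous stereocentres, including the trans fusion and the isopropyl group cis to the C1 oxygen, would have to be set afterwards by reducing an enone and a tetrasubstituted alkylidene; A1 itself needs an enantioselective synthesis of a 1,3-diol with a tertiary carbinol next to a trisubstituted allene.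
- Comparison: on bond economy of the key step the alternative is better (three bonds and two rings against two bonds and one ring). For the conversion of the C9 ketone into the methyl-bearing alkene it is equal, since the same triflation and methylation would be needed. On stereocontrol the chosen plan is stronger, because C7 comes from carvone and C6 is set under conditions where the kinetic and thermodynamic outcomes agree. Overall step count should be similar once the preparation of A1 and the extra reductions are counted.

Alternative 2: The cut is C6–C8. The β-silyl divinyl ketone A3 (a cycloheptene C5=C6 acylated at C5 by a 2-methyl-3-trimethylsilylpropenoyl unit) would undergo a silicon-directed Nazarov closure with FeCl3 or BF3·OEt2; conrotatory closure forms C6–C8 and loss of the Me3Si group places the alkene at C8=C9, giving the trans-fused 2-methylcyclopentenone A4.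
- In its favour: the C9 methyl group is in place from the start, so no triflation and methylation are needed; C5 is α to the C10 ketone in A4 and can be equilibrated to the trans fusion, which is better than the irreversible protonation of step 14; C1, C3 and C7 already have their final configuration.
- Against it here: the cut leaves the fully substituted cycloheptene of A3 with three stereocentres still to be made, so the seven-membered ring is postponed and not solved. The sense of conrotation must be controlled by the C7 isopropyl group to set C6. A Lewis acid meets a tertiary silyl ether that is homoallylic to the pentadienyl cation. Afterwards the C10 ketone has to be removed and the alkene moved from C8=C9 to C9=C10.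
- Comparison: for the five-membered ring and the ring fusion the alternative is equal or better, and its annulation is shorter than steps 7 to 15. It makes no use of the chiral pool for the seven-membered ring, however, so the total count depends on an unsolved precursor, and its mechanism (cationic electrocyclisation) is less compatible with the C3 carbinol than the radical ring expansion.

Alternative 3: The cut is C1–C7. The bromo aldehyde A5 (a trans-disubstituted cyclopentene carrying the C4–C3–C2–C1 aldehyde chain on C5 and a 3-bromo-2-methylpropenyl group on C6) would be treated with CrCl2 (divalent chromium); the allylchromium species would add through its γ-carbon C7 to the C1 aldehyde in an intramolecular Nozaki–Hiyama allylation to give the bicyclic isopropenyl carbinol A6.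
- In its favour: the seven-membered ring, C1 and C7 are made in one mild step; the C1 hydroxyl appears free and, as drawn in A6, already cis to the C7 substituent, so direct acylation could replace the inversion of step 17 (here the alternative is better); the cyclopentene with its methyl group and the ring fusion are carried in, so the end game after the key step is shorter.
- Against it here: the two new centres must come out cis to each other and in the right sense relative to C6, while open-chain allylchromium additions favour the anti product through a chair transition state, and how this translates to a seven-membered ring closure is not reliably predictable. The closure of a seven-membered ring from an open chain is entropically less favoured. A5 needs three stereocentres from asymmetric synthesis, and the isopropenyl group would later have to be hydrogenated in the presence of the ring alkene.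
- Comparison: on paper the alternative builds more stereochemical information in its key step (step 6 builds none) and is shorter after the key step. The chosen plan has a ring expansion with no stereochemical risk and takes C7 from the chiral pool; in overall step count the two are probably comparable because of the effort hidden in A5.

Key step: step 6

Remarks: (a) The configurations of 8 and 12 were checked against 30 and (R)-carvone: both carry isopropyl α and the C1 oxygen β, and no correction is needed. C1 is deliberately carried as the β epimer from 5 to 27 and inverted in step 17, and the γ-oxidation of step 3 is assumed to give this trans isomer. (b) Allyl bromide (13) serves as the acetonyl equivalent because its unmasking needs no strong acid, and C6 is alkylated on 12 before the C3 carbinol is made.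

Step 1
Reactants: 1 (R)-carvone
Product: 2 (R)-carvotanacetone, (5R)-5-isopropyl-2-methylcyclohex-2-en-1-one
Conditions: H2 (1 atm), RhCl(PPh3)3 (2 mol %), PhMe, rt
Reagents that add atoms: none
Why: Homogeneous hydrogenation with RhCl(PPh3)3 is selective for the unhindered 1,1-disubstituted alkene over the conjugated trisubstituted enone alkene; the stereocentre (the future C7) is not touched.

Step 2
Reactants: 2 (R)-carvotanacetone
Product: 4 (5R)-5-isopropyl-2-methyl-1-(trimethylsilyloxy)cyclohexa-1,3-diene, via bromomagnesium dienolate 3 (not isolated)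
Conditions: MeMgBr (1.3 equiv), FeCl3 (5 mol %), Et2O, −20 → 0 °C; then Me3SiCl, Et3N, DMPU, 0 °C → rt
Reagents that add atoms: chlorotrimethylsilane, C[Si](C)(C)Cl
Why: MeMgBr with catalytic FeCl3 acts as a base and not as a nucleophile and removes a γ-hydrogen, giving the through-conjugated magnesium dienolate 3, which is O-silylated to the linear (thermodynamic) silyl dienol ether; this is the established way to extended dienol ethers of cyclohexenones that have γ-hydrogens.

Step 3
Reactants: 4 (5R)-5-isopropyl-2-methyl-1-(trimethylsilyloxy)cyclohexa-1,3-diene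
Product: 5 (4R,5R)-4-hydroxy-5-isopropyl-2-methylcyclohex-2-en-1-one (OH trans to isopropyl)
Conditions: mCPBA, NaHCO3, CH2Cl2, −20 °C; then 1 M HCl, THF, 0 °C
Reagents that add atoms: mCPBA, O=C(OO)c1cccc(Cl)c1
Why: Vinylogous Rubottom oxidation: the peracid oxidises the terminal double bond of the dienol ether at the γ-carbon from the face anti to the neighbouring isopropyl group, and collapse of the oxirane on acidic work-up gives the γ-hydroxy enone; the new stereocentre (the future C1) is thereby set with oxygen β, trans to isopropyl, which is the epimer wanted at this stage.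

Step 4
Reactants: 5 (4R,5R)-4-hydroxy-5-isopropyl-2-methylcyclohex-2-en-1-one
Product: 6 (4R,5R)-4-(tert-butyldimethylsilyloxy)-5-isopropyl-2-methylcyclohex-2-en-1-one
Conditions: t-BuMe2SiCl, imidazole, DMF, rt
Reagents that add atoms: tert-butyldimethylsilyl chloride, CC(C)(C)[Si](C)(C)Cl
Why: Standard silylation of a secondary allylic alcohol; the tert-butyldimethylsilyl ether is chosen because it should survive hydride, zinc carbenoid, FeCl3/DMF, amide bases, alkaline peroxide, SmI2 and Li/NH3 and is removed by fluoride at the end.

Step 5
Reactants: 6 (4R,5R)-4-(tert-butyldimethylsilyloxy)-5-isopropyl-2-methylcyclohex-2-en-1-one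
Product: 8 (4S,5R)-4-(tert-butyldimethylsilyloxy)-5-isopropyl-2-methyl-1-(trimethylsilyloxy)cyclohex-1-ene, via lithium enolate 7 (not isolated)
Conditions: LiBH(s-Bu)3, THF, −78 °C; then Me3SiCl, Et3N, −78 → 0 °C
Reagents that add atoms: chlorotrimethylsilane, C[Si](C)(C)Cl
Why: LiBH(s-Bu)3 delivers hydride 1,4 to the β-unsubstituted enone, and O-silylation of the lithium enolate 7 fixes the enol ether double bond between the carbonyl carbon and the methyl-bearing carbon (regiospecific enolate trapping); the silyloxy group is γ to the enolate carbon and cannot be eliminated, and no new stereocentre is formed.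

Step 6
Reactants: 8 (4S,5R)-4-(tert-butyldimethylsilyloxy)-5-isopropyl-2-methyl-1-(trimethylsilyloxy)cyclohex-1-ene; 9 diiodomethane
Product: 12 (5S,6R)-5-(tert-butyldimethylsilyloxy)-6-isopropyl-3-methylcyclohept-2-en-1-one, via silyloxycyclopropane 10 (not isolated), via 3-chloro ketone 11 (not isolated)
Conditions: (a) Et2Zn, CH2I2, PhMe, 0 °C → rt; (b) FeCl3, DMF, 0 °C → rt; (c) NaOAc, MeOH, reflux (telescoped)
Reagents that add atoms: diiodomethane (9), ICI
Why: The zinc carbenoid EtZnCH2I (Furukawa variant of the Simmons–Smith reaction) transfers CH2 to the electron-rich tetrasubstituted enol ether in a concerted butterfly [2+1] addition, forming C3–C4 and C4–C5 and the silyloxycyclopropane 10. FeCl3 in DMF then oxidises 10 by one electron, and the oxygen-centred radical cation cleaves the strained C3–C5 bond shared by the three- and six-membered rings, which gives the C5 carbonyl and the tertiary C3 radical. Chlorine transfer from a second FeCl3 gives the 3-chloro ketone 11, and NaOAc removes HCl by E1cB through the C4 enolate, placing the double bond at C3=C4 in conjugation. The closest known reaction type is the Saegusa–Ito-type one-carbon ring expansion of 1-silyloxybicyclo[n.1.0]alkanes to cycloalk-2-enones, which tolerates a methyl group on the second bridgehead. Mode of closure: the three-membered ring closes by cheletropic methylene transfer, whereas the seven-membered ring is not closed end to end but results from scission of the zero-atom bridge of the bicyclo[4.1.0]heptane. No stereocentre is created: the two cyclopropane centres of 10 and the C3 centre of 11 are erased, and C1 and C7 are not enolisable positions of 12. The selectivity needed is insertion on the methyl-bearing side, which is secured by the regiodefined enol ether from step 5 and by cleavage of the internal cyclopropane bond; the enol ether is the only alkene, and FeCl3 complexed by DMF should leave the C1 silyl ether intact.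

Step 7
Reactants: 12 (5S,6R)-5-(tert-butyldimethylsilyloxy)-6-isopropyl-3-methylcyclohept-2-en-1-one; 13 allyl bromide
Product: 15 6β-allyl-1β-(tert-butyldimethylsilyloxy)-7α-isopropyl-3-methylcyclohept-3-en-5-one (core numbering), via lithium dienolate 14 (not isolated)
Conditions: LiN(i-Pr)2, THF, −78 °C; then allyl bromide, DMPU, −78 → −20 °C
Reagents that add atoms: allyl bromide (13), C=CCBr
Why: LiN(i-Pr)2 removes the α′-hydrogen at C6 kinetically to give the cross-conjugated dienolate 14 (γ-deprotonation needs equilibrating conditions), and SN2 allylation takes place anti to the adjacent C7 isopropyl group, setting C6 with the side chain β; this trans isomer is also the thermodynamic one, so later epimerisation at C6 can only reinforce it.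

Step 8
Reactants: 15 6β-allyl-1β-(tert-butyldimethylsilyloxy)-7α-isopropyl-3-methylcyclohept-3-en-5-one
Product: 16 6β-allyl-1β-(tert-butyldimethylsilyloxy)-3α,4α-epoxy-7α-isopropyl-3β-methylcycloheptan-5-one
Conditions: 30% H2O2, NaOH (aq), MeOH, 0 °C
Reagents that add atoms: hydrogen peroxide, OO
Why: Weitz–Scheffer nucleophilic epoxidation: hydroperoxide adds to C3 from the α face, anti to the β silyloxy group at the 1,3-related C1 (the same sense as the epoxidation of carvone trans to its 1,3-related substituent), and the enolate closes the oxirane on that face, which sets C3 (O α, CH3 β); the isolated allyl alkene does not react with the nucleophilic oxidant.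

Step 9
Reactants: 16 6β-allyl-1β-(tert-butyldimethylsilyloxy)-3α,4α-epoxy-7α-isopropyl-3β-methylcycloheptan-5-one
Product: 17 6β-allyl-1β-(tert-butyldimethylsilyloxy)-3α-hydroxy-7α-isopropyl-3β-methylcycloheptan-5-one
Conditions: SmI2 (2.5 equiv), THF–MeOH, −90 °C
Reagents that add atoms: none
Why: SmI2 reduces the ketone to a ketyl that cleaves the adjacent C4–O bond of the α,β-epoxy ketone, giving the β-hydroxy ketone without touching the C3–O bond, so the C3 configuration is kept; at −90 °C with MeOH as proton source neither dehydration nor reduction of the ketone or the alkene is expected.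

Step 10
Reactants: 17 6β-allyl-1β-(tert-butyldimethylsilyloxy)-3α-hydroxy-7α-isopropyl-3β-methylcycloheptan-5-one
Product: 18 6β-allyl-1β-(tert-butyldimethylsilyloxy)-7α-isopropyl-3β-methyl-3α-(triethylsilyloxy)cycloheptan-5-one
Conditions: Et3SiOTf, 2,6-lutidine, CH2Cl2, −78 °C
Reagents that add atoms: triethylsilyl trifluoromethanesulfonate, CC[Si](CC)(CC)OS(=O)(=O)C(F)(F)F
Why: A silyl triflate with a hindered pyridine silylates the tertiary aldol-type hydroxyl at low temperature without enolising the ketone; capping the hydroxyl shuts down retro-aldol opening of the 3-hydroxycycloheptanone and keeps an alkoxide out of steps 12 to 15.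

Step 11
Reactants: 18 6β-allyl-1β-(tert-butyldimethylsilyloxy)-7α-isopropyl-3β-methyl-3α-(triethylsilyloxy)cycloheptan-5-one
Product: 19 1β-(tert-butyldimethylsilyloxy)-7α-isopropyl-3β-methyl-6β-(2-oxopropyl)-3α-(triethylsilyloxy)cycloheptan-5-one
Conditions: PdCl2 (10 mol %), CuCl (1 equiv), O2 (1 atm), DMF–H2O (7:1), rt
Reagents that add atoms: water, O
Why: Wacker–Tsuji oxidation converts the terminal alkene into the methyl ketone (Markovnikov attack of water on the PdCl2-bound alkene, reoxidation by CuCl/O2), giving the 1,4-diketone under nearly neutral conditions that the silyl ethers should tolerate.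

Step 12
Reactants: 19 1β-(tert-butyldimethylsilyloxy)-7α-isopropyl-3β-methyl-6β-(2-oxopropyl)-3α-(triethylsilyloxy)cycloheptan-5-one
Product: 20 1β-(tert-butyldimethylsilyloxy)-5-hydroxy-7α-isopropyl-3β-methyl-3α-(triethylsilyloxy)-6αH-bicyclo[5.3.0]decan-9-one (C5 configuration open)
Conditions: LiN(SiMe3)2 (1.1 equiv), THF, −78 → −20 °C; aq. NH4Cl
Reagents that add atoms: none
Why: The hindered amide deprotonates the unhindered methyl group of the methyl ketone kinetically, and the enolate adds to the C5 ketone in a 5-(enolexo)-exo-trig aldol that forms C5–C10 and the five-membered ring; working at low temperature avoids the C4 enolate and the E1cB loss of the C3 silyloxy group that an equilibrating hydroxide-mediated condensation would risk, and the C5 carbinol configuration is immaterial.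

Step 13
Reactants: 20 1β-(tert-butyldimethylsilyloxy)-5-hydroxy-7α-isopropyl-3β-methyl-3α-(triethylsilyloxy)-6αH-bicyclo[5.3.0]decan-9-one
Product: 22 1β-(tert-butyldimethylsilyloxy)-7α-isopropyl-3β-methyl-3α-(triethylsilyloxy)-6αH-bicyclo[5.3.0]dec-5(10)-en-9-one, via tertiary mesylate 21 (not isolated)
Conditions: MsCl, Et3N, DMAP (cat.), CH2Cl2, 0 °C → rt
Reagents that add atoms: none
Why: Sulfonylation of the tertiary aldol hydroxyl (sulfene pathway) followed by E1cB elimination through the C9 enolate gives the conjugated cyclopentenone with the double bond C5=C10; amine bases at room temperature should not disturb C6 or the silyl ethers.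

Step 14
Reactants: 22 1β-(tert-butyldimethylsilyloxy)-7α-isopropyl-3β-methyl-3α-(triethylsilyloxy)-6αH-bicyclo[5.3.0]dec-5(10)-en-9-one
Product: 24 1β-(tert-butyldimethylsilyloxy)-7α-isopropyl-3β-methyl-3α-(triethylsilyloxy)-5βH,6αH-bicyclo[5.3.0]dec-9-en-9-yl trifluoromethanesulfonate, via lithium enolate 23 (not isolated)
Conditions: Li, NH3 (l), THF, t-BuOH (1 equiv), −78 °C; isoprene; evaporate NH3; then PhNTf2, THF, −78 °C → rt
Reagents that add atoms: N-phenylbis(trifluoromethanesulfonimide), O=S(=O)(N(c1ccccc1)S(=O)(=O)C(F)(F)F)C(F)(F)F
Why: Dissolving-metal reduction of the enone: the β-carbanion at C5 is protonated to give the more stable trans ring fusion (H5 β, anti to H6 α, both ring bonds equatorial on the seven-membered ring), and the regiodefined lithium enolate 23 is trapped on oxygen as the alkenyl triflate with the double bond fixed at C9=C10 (reductive enolate trapping).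

Step 15
Reactants: 24 1β-(tert-butyldimethylsilyloxy)-7α-isopropyl-3β-methyl-3α-(triethylsilyloxy)-5βH,6αH-bicyclo[5.3.0]dec-9-en-9-yl trifluoromethanesulfonate; 25 dimethylzinc
Product: 26 1β-(tert-butyldimethylsilyloxy)-7α-isopropyl-3β,9-dimethyl-3α-(triethylsilyloxy)-5βH,6αH-bicyclo[5.3.0]dec-9-ene
Conditions: Me2Zn, Pd(PPh3)4 (5 mol %), THF, 0 → 50 °C
Reagents that add atoms: dimethylzinc (25), C[Zn]C
Why: Negishi cross-coupling of the alkenyl triflate with Me2Zn under zerovalent-palladium catalysis replaces the triflate by methyl with retention of the alkene position; no stereocentre is involved.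

Step 16
Reactants: 26 1β-(tert-butyldimethylsilyloxy)-7α-isopropyl-3β,9-dimethyl-3α-(triethylsilyloxy)-5βH,6αH-bicyclo[5.3.0]dec-9-ene
Product: 27 7α-isopropyl-3β,9-dimethyl-5βH,6αH-bicyclo[5.3.0]dec-9-ene-1β,3α-diol
Conditions: Bu4NF (4 equiv), THF, rt → 50 °C
Reagents that add atoms: none
Why: Fluoride cleaves both silyl ethers (the hindered secondary tert-butyldimethylsilyl ether needs mild warming); the diol has no group sensitive to the basic fluoride.

Step 17
Reactants: 27 7α-isopropyl-3β,9-dimethyl-5βH,6αH-bicyclo[5.3.0]dec-9-ene-1β,3α-diol; 28 isovanillic acid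
Product: 29 3α-hydroxy-7α-isopropyl-3β,9-dimethyl-5βH,6αH-bicyclo[5.3.0]dec-9-en-1α-yl 3-hydroxy-4-methoxybenzoate
Conditions: PPh3, DIAD, THF, 0 °C → rt
Reagents that add atoms: isovanillic acid (28), COc1ccc(C(=O)O)cc1O
Why: Mitsunobu esterification: the secondary C1–OH is activated as the alkoxyphosphonium ion and displaced by the carboxylate with inversion, giving the 1α ester cis to isopropyl; the tertiary C3–OH cannot be displaced, and the carboxylic acid, far more acidic than the phenol, is the pronucleophile that reacts.

Step 18
Reactants: 29 3α-hydroxy-7α-isopropyl-3β,9-dimethyl-5βH,6αH-bicyclo[5.3.0]dec-9-en-1α-yl 3-hydroxy-4-methoxybenzoate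
Product: 30 (1R,3R,5S,6R,7S,9R,10S)-9α,10α-epoxy-3-hydroxy-7-isopropyl-3,9-dimethylbicyclo[5.3.0]dec-1-yl 3-hydroxy-4-methoxybenzoate (core numbering; CNP0106636.1)
Conditions: mCPBA, NaHCO3, CH2Cl2, 0 °C
Reagents that add atoms: mCPBA, O=C(OO)c1cccc(Cl)c1
Why: Prilezhaev epoxidation of the only alkene: syn transfer of oxygen sets C9 and C10 together, and attack is expected on the α face, anti to the pseudoaxial allylic C5–H and assisted by hydrogen bonding to the α-oriented C3–OH; the bicarbonate buffer protects the epoxide from the acid by-product.

Compound list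

1 | (R)-carvone | CC1=CC[C@H](CC1=O)C(C)=C | starting material
2 | (R)-carvotanacetone, (5R)-5-isopropyl-2-methylcyclohex-2-en-1-one | CC1=CC[C@H](CC1=O)C(C)C | intermediate
3 | bromomagnesium (5R)-5-isopropyl-2-methylcyclohexa-1,3-dien-1-olate (not isolated) | CC1=C(O[Mg]Br)C[C@H](C(C)C)C=C1 | intermediate
4 | (5R)-5-isopropyl-2-methyl-1-(trimethylsilyloxy)cyclohexa-1,3-diene | CC1=C(O[Si](C)(C)C)C[C@H](C(C)C)C=C1 | intermediate
5 | (4R,5R)-4-hydroxy-5-isopropyl-2-methylcyclohex-2-en-1-one | CC1=C[C@H](O)[C@H](CC1=O)C(C)C | intermediate
6 | (4R,5R)-4-(tert-butyldimethylsilyloxy)-5-isopropyl-2-methylcyclohex-2-en-1-one | CC1=C[C@H](O[Si](C)(C)C(C)(C)C)[C@H](CC1=O)C(C)C | intermediate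
7 | lithium (4S,5R)-4-(tert-butyldimethylsilyloxy)-5-isopropyl-2-methylcyclohex-1-en-1-olate (not isolated) | [Li]OC1=C(C)C[C@H](O[Si](C)(C)C(C)(C)C)[C@@H](C(C)C)C1 | intermediate
8 | (4S,5R)-4-(tert-butyldimethylsilyloxy)-5-isopropyl-2-methyl-1-(trimethylsilyloxy)cyclohex-1-ene | C[Si](C)(C)OC1=C(C)C[C@H](O[Si](C)(C)C(C)(C)C)[C@@H](C(C)C)C1 | intermediate
9 | diiodomethane | ICI | starting material
10 | (3R,4S)-4-(tert-butyldimethylsilyloxy)-3-isopropyl-6-methyl-1-(trimethylsilyloxy)bicyclo[4.1.0]heptane, either cyclopropane face (not isolated) | C[Si](C)(C)OC12CC2(C)C[C@H](O[Si](C)(C)C(C)(C)C)[C@@H](C(C)C)C1 | intermediate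
11 | (5S,6R)-5-(tert-butyldimethylsilyloxy)-3-chloro-6-isopropyl-3-methylcycloheptan-1-one, C3 epimers (not isolated) | CC(C)(C)[Si](C)(C)O[C@H]1CC(C)(Cl)CC(=O)C[C@@H]1C(C)C | intermediate
12 | (5S,6R)-5-(tert-butyldimethylsilyloxy)-6-isopropyl-3-methylcyclohept-2-en-1-one | CC(C)(C)[Si](C)(C)O[C@H]1CC(C)=CC(=O)C[C@@H]1C(C)C | intermediate
13 | allyl bromide | C=CCBr | starting material
14 | lithium cross-conjugated dienolate of 12, O–C5=C6 and C3=C4 (not isolated) | CC(C)(C)[Si](C)(C)O[C@H]1CC(C)=CC(O[Li])=C[C@@H]1C(C)C | intermediate
15 | 6β-allyl-1β-(tert-butyldimethylsilyloxy)-7α-isopropyl-3-methylcyclohept-3-en-5-one | CC(C)(C)[Si](C)(C)O[C@H]1CC(C)=CC(=O)[C@@H](CC=C)[C@@H]1C(C)C | intermediate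
16 | 6β-allyl-1β-(tert-butyldimethylsilyloxy)-3α,4α-epoxy-7α-isopropyl-3β-methylcycloheptan-5-one | CC(C)(C)[Si](C)(C)O[C@H]1C[C@]2(C)O[C@@H]2C(=O)[C@@H](CC=C)[C@@H]1C(C)C | intermediate
17 | 6β-allyl-1β-(tert-butyldimethylsilyloxy)-3α-hydroxy-7α-isopropyl-3β-methylcycloheptan-5-one | CC(C)(C)[Si](C)(C)O[C@H]1C[C@](C)(O)CC(=O)[C@@H](CC=C)[C@@H]1C(C)C | intermediate
18 | 6β-allyl-1β-(tert-butyldimethylsilyloxy)-7α-isopropyl-3β-methyl-3α-(triethylsilyloxy)cycloheptan-5-one | CC(C)(C)[Si](C)(C)O[C@H]1C[C@](C)(O[Si](CC)(CC)CC)CC(=O)[C@@H](CC=C)[C@@H]1C(C)C | intermediate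
19 | 1β-(tert-butyldimethylsilyloxy)-7α-isopropyl-3β-methyl-6β-(2-oxopropyl)-3α-(triethylsilyloxy)cycloheptan-5-one | CC(C)(C)[Si](C)(C)O[C@H]1C[C@](C)(O[Si](CC)(CC)CC)CC(=O)[C@@H](CC(C)=O)[C@@H]1C(C)C | intermediate
20 | 1β-(tert-butyldimethylsilyloxy)-5-hydroxy-7α-isopropyl-3β-methyl-3α-(triethylsilyloxy)-6αH-bicyclo[5.3.0]decan-9-one, C5 configuration open | CC(C)(C)[Si](C)(C)O[C@H]1C[C@](C)(O[Si](CC)(CC)CC)CC2(O)CC(=O)C[C@H]2[C@@H]1C(C)C | intermediate
21 | C5 methanesulfonate of 20 (not isolated) | CC(C)(C)[Si](C)(C)O[C@H]1C[C@](C)(O[Si](CC)(CC)CC)CC2(OS(C)(=O)=O)CC(=O)C[C@H]2[C@@H]1C(C)C | intermediate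
22 | 1β-(tert-butyldimethylsilyloxy)-7α-isopropyl-3β-methyl-3α-(triethylsilyloxy)-6αH-bicyclo[5.3.0]dec-5(10)-en-9-one | CC(C)(C)[Si](C)(C)O[C@H]1C[C@](C)(O[Si](CC)(CC)CC)CC2=CC(=O)C[C@H]2[C@@H]1C(C)C | intermediate
23 | lithium enolate (O–C9=C10) of the trans-fused ketone, 5βH,6αH (not isolated) | CC(C)(C)[Si](C)(C)O[C@H]1C[C@](C)(O[Si](CC)(CC)CC)C[C@H]2[C@@H](CC(O[Li])=C2)[C@@H]1C(C)C | intermediate
24 | 1β-(tert-butyldimethylsilyloxy)-7α-isopropyl-3β-methyl-3α-(triethylsilyloxy)-5βH,6αH-bicyclo[5.3.0]dec-9-en-9-yl trifluoromethanesulfonate | CC(C)(C)[Si](C)(C)O[C@H]1C[C@](C)(O[Si](CC)(CC)CC)C[C@H]2[C@@H](CC(OS(=O)(=O)C(F)(F)F)=C2)[C@@H]1C(C)C | intermediate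
25 | dimethylzinc | C[Zn]C | starting material
26 | 1β-(tert-butyldimethylsilyloxy)-7α-isopropyl-3β,9-dimethyl-3α-(triethylsilyloxy)-5βH,6αH-bicyclo[5.3.0]dec-9-ene | CC(C)(C)[Si](C)(C)O[C@H]1C[C@](C)(O[Si](CC)(CC)CC)C[C@H]2[C@@H](CC(C)=C2)[C@@H]1C(C)C | intermediate
27 | 7α-isopropyl-3β,9-dimethyl-5βH,6αH-bicyclo[5.3.0]dec-9-ene-1β,3α-diol | O[C@H]1C[C@](C)(O)C[C@H]2[C@@H](CC(C)=C2)[C@@H]1C(C)C | intermediate
28 | isovanillic acid (3-hydroxy-4-methoxybenzoic acid) | COc1ccc(C(=O)O)cc1O | starting material
29 | 3α-hydroxy-7α-isopropyl-3β,9-dimethyl-5βH,6αH-bicyclo[5.3.0]dec-9-en-1α-yl 3-hydroxy-4-methoxybenzoate | COc1ccc(C(=O)O[C@@H]2C[C@](C)(O)C[C@H]3[C@@H](CC(C)=C3)[C@@H]2C(C)C)cc1O | intermediate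
30 | (1R,3R,5S,6R,7S,9R,10S)-9α,10α-epoxy-3-hydroxy-7-isopropyl-3,9-dimethylbicyclo[5.3.0]dec-1-yl 3-hydroxy-4-methoxybenzoate (core numbering; CNP0106636.1) | COc1ccc(C(=O)O[C@@H]2C[C@](C)(O)C[C@H]3[C@@H](C[C@@]4(C)O[C@@H]34)[C@@H]2C(C)C)cc1O | target

Total step count: 18. Longest linear sequence: 18 steps, from 1 to 30; 9, 13, 25 and 28 are commercial and enter directly.

Least certain steps

Step 6 (key step). Most likely to go wrong: incomplete methylene transfer to the hindered tetrasubstituted enol ether, with loss of the enol silyl group to the zinc iodide that forms. In the iron stage, cleavage of the C1 silyl ether or unselective dehydrochlorination may occur; under NaOAc/MeOH a vinylogous elimination of the C1 silyloxy group through the γ-enolate is also conceivable. Fallback: from 8, dibromocarbene addition (CHBr3, KOt-Bu, pentane, −30 °C) should give the dibromocyclopropane F1, whose cyclopropyl-to-allyl cation opening on warming, with loss of Me3SiBr, gives the 2-bromo enone F2. Hydrogenolysis of the C–Br bond with formate under zerovalent-palladium catalysis (Pd(OAc)2, PPh3, HCO2H, Et3N, DMF, 60 °C) returns to the route at 12. This replaces the oxidative radical cleavage by a cationic opening and needs no FeCl3.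

Step 3. Most likely to go wrong: oxygen transfer to the tetrasubstituted enol ether double bond (hydroxylation at the methyl-bearing α-carbon) in competition with the γ-position, and incomplete anti selectivity relative to the isopropyl group. Fallback: from 4, dye-sensitised photo-oxygenation (O2, tetraphenylporphyrin, hν, CH2Cl2, −78 °C). Singlet oxygen adds across the diene termini in a [4+2] sense, which fixes the new C–O bond at the γ-carbon, and silyl transfer with hydrolysis of the endoperoxide gives the γ-hydroperoxy enone F3; reduction with PPh3 returns to the route at 5.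

Step 8. Most likely to go wrong: poor facial selectivity of hydroperoxide addition on the flexible cycloheptenone, which would give the wrong C3 carbinol; base-induced vinylogous loss of the C1 silyloxy group is a lesser risk. Fallback: from 15, 1,2-reduction under Luche conditions (NaBH4, CeCl3·7H2O, MeOH, −78 °C) to the equatorial 5α-allylic alcohol F4, then hydroxyl-directed epoxidation (VO(acac)2, t-BuOOH, CH2Cl2), which delivers oxygen syn to the 5α-hydroxyl, to the epoxy alcohol F5. Dess–Martin oxidation of the carbinol returns to the route at 16.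

Step 17. Most likely to go wrong: slow SN2 displacement at the hindered secondary carbinol next to the isopropyl-bearing carbon, so that elimination or acylation with retention through an acyloxyphosphonium path competes; the only moderate acidity of 28 aggravates this. Fallback: from 27, Mitsunobu inversion with the more acidic 4-nitrobenzoic acid to the inverted 4-nitrobenzoate F6, then methanolysis (K2CO3, MeOH) to the 1α-alcohol F7. Carbodiimide/DMAP acylation (retention) with 3-acetoxy-4-methoxybenzoic acid F8 (from 28 with Ac2O, pyridine) gives the protected ester F9, and selective cleavage of the aryl acetate (K2CO3, MeOH, 0 °C) returns to the route at 29.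

Step 18. Most likely to go wrong: attack of the peracid on the β face, or acid-promoted opening of the epoxide (a β epoxide could be opened transannularly by the α C3–OH); oxidation of the electron-rich phenol is a minor risk. Fallback: from 26, bromohydrin formation (NBS, THF–H2O; bromonium ion on the more accessible face, water opening trans at the tertiary C9) to the 9α-hydroxy-10β-bromide F10. Base-induced closure (K2CO3, MeOH) places the oxygen on the face opposite to that attacked by the electrophile and gives the silylated α-epoxide F11. Desilylation (Bu4NF, THF) gives the epoxy diol F12, and Mitsunobu esterification with 28 under the conditions of step 17 returns to the route at 30.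

## Further compounds

F1 | step 6 | (3R,4S)-7,7-dibromo-4-(tert-butyldimethylsilyloxy)-3-isopropyl-6-methyl-1-(trimethylsilyloxy)bicyclo[4.1.0]heptane | C[Si](C)(C)OC12C(Br)(Br)C2(C)C[C@H](O[Si](C)(C)C(C)(C)C)[C@@H](C(C)C)C1
F2 | step 6 | (5S,6R)-2-bromo-5-(tert-butyldimethylsilyloxy)-6-isopropyl-3-methylcyclohept-2-en-1-one | CC(C)(C)[Si](C)(C)O[C@H]1CC(C)=C(Br)C(=O)C[C@@H]1C(C)C
F3 | step 3 | (4R,5R)-4-hydroperoxy-5-isopropyl-2-methylcyclohex-2-en-1-one | CC1=C[C@H](OO)[C@H](CC1=O)C(C)C
F4 | step 8 | 6β-allyl-1β-(tert-butyldimethylsilyloxy)-7α-isopropyl-3-methylcyclohept-3-en-5α-ol | CC(C)(C)[Si](C)(C)O[C@H]1CC(C)=C[C@H](O)[C@@H](CC=C)[C@@H]1C(C)C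
F5 | step 8 | 6β-allyl-1β-(tert-butyldimethylsilyloxy)-3α,4α-epoxy-7α-isopropyl-3β-methylcycloheptan-5α-ol | CC(C)(C)[Si](C)(C)O[C@H]1C[C@]2(C)O[C@@H]2[C@H](O)[C@@H](CC=C)[C@@H]1C(C)C
F6 | step 17 | 3α-hydroxy-7α-isopropyl-3β,9-dimethyl-5βH,6αH-bicyclo[5.3.0]dec-9-en-1α-yl 4-nitrobenzoate | O=C(O[C@@H]1C[C@](C)(O)C[C@H]2[C@@H](CC(C)=C2)[C@@H]1C(C)C)c1ccc(cc1)[N+](=O)[O-]
F7 | step 17 | 7α-isopropyl-3β,9-dimethyl-5βH,6αH-bicyclo[5.3.0]dec-9-ene-1α,3α-diol | O[C@@H]1C[C@](C)(O)C[C@H]2[C@@H](CC(C)=C2)[C@@H]1C(C)C
F8 | step 17 | 3-acetoxy-4-methoxybenzoic acid | COc1ccc(C(=O)O)cc1OC(C)=O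
F9 | step 17 | 3α-hydroxy-7α-isopropyl-3β,9-dimethyl-5βH,6αH-bicyclo[5.3.0]dec-9-en-1α-yl 3-acetoxy-4-methoxybenzoate | COc1ccc(C(=O)O[C@@H]2C[C@](C)(O)C[C@H]3[C@@H](CC(C)=C3)[C@@H]2C(C)C)cc1OC(C)=O
F10 | step 18 | 10β-bromo-1β-(tert-butyldimethylsilyloxy)-7α-isopropyl-3β,9β-dimethyl-3α-(triethylsilyloxy)-5βH,6αH-bicyclo[5.3.0]decan-9α-ol | CC(C)(C)[Si](C)(C)O[C@H]1C[C@](C)(O[Si](CC)(CC)CC)C[C@H]2[C@@H](C[C@@](C)(O)[C@@H]2Br)[C@@H]1C(C)C
F11 | step 18 | 1β-(tert-butyldimethylsilyloxy)-9α,10α-epoxy-7α-isopropyl-3β,9β-dimethyl-3α-(triethylsilyloxy)-5βH,6αH-bicyclo[5.3.0]decane | CC(C)(C)[Si](C)(C)O[C@H]1C[C@](C)(O[Si](CC)(CC)CC)C[C@H]2[C@@H](C[C@@]3(C)O[C@@H]23)[C@@H]1C(C)C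
F12 | step 18 | 9α,10α-epoxy-7α-isopropyl-3β,9β-dimethyl-5βH,6αH-bicyclo[5.3.0]decane-1β,3α-diol | O[C@H]1C[C@](C)(O)C[C@H]2[C@@H](C[C@@]3(C)O[C@@H]23)[C@@H]1C(C)C
A1 | alternative 1 | allene-yne: bis-silylated diol with terminal alkyne C10≡C5 and allene C7=C6=C8 (isopropyl on C7) | CC(C)(C)[Si](C)(C)O[C@H](C[C@](C)(O[Si](C)(C)C(C)(C)C)CC#C)C(C(C)C)=C=C
A2 | alternative 1 | bicyclic dienone (C5=C10, C9=O, C6=C7) | CC(C)(C)[Si](C)(C)O[C@@H]1C[C@](C)(O[Si](C)(C)C(C)(C)C)CC2=CC(=O)CC2=C1C(C)C
A3 | alternative 2 | β-silyl divinyl ketone: cycloheptene C5=C6 bearing a 2-methyl-3-(trimethylsilyl)propenoyl group on C5 | CC(C)(C)[Si](C)(C)O[C@@H]1C[C@](C)(O[Si](C)(C)C(C)(C)C)CC(C(=O)C(C)=C[Si](C)(C)C)=C[C@@H]1C(C)C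
A4 | alternative 2 | trans-fused 2-methylcyclopentenone (C10=O, C8=C9) | CC(C)(C)[Si](C)(C)O[C@@H]1C[C@](C)(O[Si](C)(C)C(C)(C)C)C[C@H]2[C@@H](C=C(C)C2=O)[C@@H]1C(C)C
A5 | alternative 3 | bromo aldehyde: trans-disubstituted 3-methylcyclopentene with the C1 aldehyde chain on C5 and a 3-bromo-2-methylprop-1-enyl group on C6 | O=CC[C@](C)(O[Si](CC)(CC)CC)C[C@@H]1C=C(C)C[C@H]1C=C(C)CBr
A6 | alternative 3 | bicyclic isopropenyl carbinol | O[C@@H]1C[C@](C)(O[Si](CC)(CC)CC)C[C@H]2[C@@H](CC(C)=C2)[C@@H]1C(C)=C
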